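Assumption: (Z)-1-chlorobut-2-ene, 3-bromo-2-methoxyprop-1-ene and (R)-2-methylbutanoic acid are taken as catalogue chemicals; the O-8 acyl group is (R)-2-methylbutanoyl, as the SMILES encodes.

**Retrosynthetic overview**
1. Target 21 ⇐ methyl enol ether 20 (masked C2 ketone); the two esters go on one at a time: O-8 on an α-ketol, O-9 after ketone reduction.
2. 8α-O, 10β-H and 7β-isopropenyl ⇐ carane-fused silyl enol ether, by a thermal homodienyl 1,5-H shift (cyclopropane = masked isopropenyl) followed by enolate hydroxylation.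
3. Ring A (formed second) ⇐ enol-ether ring-closing metathesis of a 4-vinyl/10-(2-methoxyallyl) ketone.
4. Key step: C4–C5 bond (quaternary C5 and the C4 methyl stereocentre) plus the C10 side chain ⇐ tandem anionic oxy-Cope/enolate alkylation of a (Z)-crotyl carbinol.
5. Ring B (present from the start) ⇐ (+)-3-carene via car-3-en-5-one; no Robinson annulation is used.

Numbering: decalin-type intermediates carry eremophilane numbers (C4-CH3 = C15, C5-CH3 = C14, isopropenyl on C7, C10 = ring-fusion CH). "8,11-cyclo" denotes the carane cyclopropane bond C8–C11. β is the face of the C5 methyl, which is also the face of the CMe2 bridge.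

**Route**

Step 1
Reactants: 1 (+)-3-carene
Product: 2 (1R,6S)-4,7,7-trimethylbicyclo[4.1.0]hept-3-en-2-one (car-3-en-5-one)
Conditions: t-BuOOH (70% aq), CrO3 (5 mol %), CH2Cl2, rt
Reagents that add atoms: tert-butyl hydroperoxide, CC(C)(C)OO
Why: Chromium-catalysed allylic oxidation attacks the ring CH2 next to the CH= terminus, the less hindered allylic site, to give the conjugated enone, and the two cyclopropane stereocentres of the chiral-pool terpene are untouched.

Step 2
Reactants: 2 car-3-en-5-one; 3 (Z)-1-chlorobut-2-ene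
Product: 5 (1R,2R,6S)-2-[(2Z)-but-2-en-1-yl]-4,7,7-trimethylbicyclo[4.1.0]hept-3-en-2-ol, via (Z)-but-2-enylbarium chloride 4 (not isolated)
Conditions: Ba* (BaI2, lithium biphenylide, THF, rt); 3, −78 °C; then 2, −78 °C; H2O
Reagents that add atoms: none
Why: Yamamoto allylbarium addition, in which the allylic barium reagent reacts at its α-carbon with retention of the Z geometry and adds 1,2 to the enone from the face anti to the gem-dimethylcyclopropane bridge, so the carbinol centre is set with crotyl α and OH β.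

Step 3
Reactants: 5 (Z)-crotyl carbinol; 6 3-bromo-2-methoxyprop-1-ene
Product: 9 (1R,3S,4R,6S)-4-[(2S)-but-3-en-2-yl]-3-(2-methoxyprop-2-en-1-yl)-4,7,7-trimethylbicyclo[4.1.0]heptan-2-one, via potassium alkoxide of the carbinol 7 (not isolated), via potassium enolate from the oxy-Cope shift 8 (not isolated)
Conditions: KH, 18-crown-6, THF, 0 → 45 °C; then 6, −78 → 0 °C
Reagents that add atoms: none
Why: Tandem anionic oxy-Cope rearrangement/enolate C-alkylation, in which the [3,3] shift runs suprafacially on the α-face through a chair transition state with the Z-methyl pseudo-axial, so the C4–C5 bond forms anti to the cyclopropane (quaternary C5, 14-Me β) with C4 configured to put 15-Me cis to 14-Me, and the regiodefined enolate (C8 is a non-enolisable cyclopropane CH) is alkylated at C10 anti to the cyclopropane, a centre that is erased in step 5 and reset in step 6.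

Step 4
Reactants: 9 diene ketone
Product: 10 (4S,5R,7S,8R,10S)-2-methoxy-8,11-cycloeremophil-2-en-9-one
Conditions: Grubbs II (5 mol %), PhMe, 80 °C
Reagents that add atoms: none
Why: Ring-closing metathesis, in which the catalyst loads on the monosubstituted vinyl group and closes onto the 1,1-disubstituted enol ether to give ring A as its methyl enol ether (masked C2 ketone) without creating a stereocentre.

Step 5
Reactants: 10 tricyclic ketone
Product: 12 (4S,5R,7S,8R)-2-methoxy-9-(trimethylsilyloxy)-8,11-cycloeremophila-2,9-diene, via potassium enolate of the tricyclic ketone 11 (not isolated)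
Conditions: KHMDS, THF, −78 → 0 °C; TMSCl, −78 °C
Reagents that add atoms: chlorotrimethylsilane, C[Si](C)(C)Cl
Why: Enolate O-silylation, in which C10–H is the only enolisable α-hydrogen (C8 is a cyclopropane CH), so the C9=C10 silyl enol ether forms regiospecifically and C10 is planarised whatever its configuration was.

Step 6
Reactants: 12 C9=C10 silyl enol ether
Product: 13 (4S,5R,7S,10S)-2-methoxy-9-(trimethylsilyloxy)eremophila-2,8,11-triene
Conditions: PhMe, sealed tube (base-washed), 210 °C
Reagents that add atoms: none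
Why: Proposed new method: a thermal homodienyl [1,5]-hydrogen shift (retro-ene) of the 2-siloxyvinylcyclopropane, in which the endo methyl of the CMe2 bridge hands a hydrogen to C10 on the β-face while the C8–C11 bond breaks, should unveil the 7β-isopropenyl group, set the cis ring fusion (10β-H) suprafacially and move the silyl enol ether to C8=C9, the closest known reaction being the pyrolysis of 2-carene to trans-isolimonene (cis-2-alkyl-1-vinylcyclopropane to 1,4-diene).

Step 7
Reactants: 13 C8=C9 silyl enol ether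
Product: 15 (4S,5R,7R,8R,10S)-8-hydroxy-2-methoxyeremophila-2,11-dien-9-one, via lithium enolate 14 (not isolated)
Conditions: MeLi, THF, 0 °C; then 2-(phenylsulfonyl)-3-phenyloxaziridine, −78 °C; H2O
Reagents that add atoms: 2-(phenylsulfonyl)-3-phenyloxaziridine, O=S(=O)(c1ccccc1)N1OC1c1ccccc1
Why: Regiospecific lithium enolate generation from the silyl enol ether followed by Davis oxaziridine α-hydroxylation, which delivers oxygen to C8 trans to the adjacent 7β-isopropenyl group to give the 8α-OH, also the equatorial and thermodynamically preferred epimer.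

Step 8
Reactants: 15 α-hydroxy ketone; 16 (R)-2-methylbutanoic acid
Product: 17 (4S,5R,7R,8R,10S)-2-methoxy-9-oxoeremophila-2,11-dien-8-yl (2R)-2-methylbutanoate
Conditions: DCC, DMAP (cat.), CH2Cl2, 0 °C → rt
Reagents that add atoms: none
Why: Steglich esterification of the only free hydroxyl under neutral carbodiimide conditions places the (R)-2-methylbutanoate on O-8 without disturbing its α-stereocentre.

Step 9
Reactants: 17 α-acyloxy ketone
Product: 18 (4S,5R,7R,8R,9S,10S)-9-hydroxy-2-methoxyeremophila-2,11-dien-8-yl (2R)-2-methylbutanoate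
Conditions: L-Selectride, THF, −78 °C; H2O
Reagents that add atoms: none
Why: Bulky-hydride ketone reduction, in which axial attack from the α-face is blocked by the syn-axial C4–C5 bond of the cis-decalin, so hydride enters from the β-face and gives the axial 9α-alcohol cis to the 8α-ester.

Step 10
Reactants: 18 hydroxy ester; 19 (E)-2-methylbut-2-enoyl chloride (tigloyl chloride)
Product: 20 (4S,5R,7R,8R,9S,10S)-2-methoxy-8-[(2R)-2-methylbutanoyloxy]eremophila-2,11-dien-9-yl (2E)-2-methylbut-2-enoate
Conditions: DMAP, Et3N, CH2Cl2, 40 °C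
Reagents that add atoms: none
Why: DMAP-catalysed acyl transfer esterifies the remaining axial secondary alcohol with the configurationally stable E-acid chloride, and no stereocentre is touched.

Step 11
Reactants: 20 diester enol ether
Product: 21 (4S,5R,7R,8R,9S,10S)-8-[(2R)-2-methylbutanoyloxy]-2-oxoeremophil-11-en-9-yl (2E)-2-methylbut-2-enoate (target)
Conditions: 0.5 M HCl (aq), THF, 0 °C
Reagents that add atoms: water, O
Why: Mild acid hydrolysis of the methyl enol ether (C3 protonation, hydration, loss of methanol) releases the C2 ketone while the esters, the isopropenyl group and all stereocentres are left intact.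

**Compound list**
1 | (+)-3-carene, (1S,6R)-3,7,7-trimethylbicyclo[4.1.0]hept-3-ene | CC1=CC[C@@H]2[C@H](C1)C2(C)C | starting material
2 | (1R,6S)-4,7,7-trimethylbicyclo[4.1.0]hept-3-en-2-one (car-3-en-5-one) | CC1=CC(=O)[C@@H]2[C@H](C1)C2(C)C | intermediate
3 | (Z)-1-chlorobut-2-ene | C/C=C\CCl | starting material
4 | (Z)-but-2-enylbarium chloride | C/C=C\C[Ba]Cl | intermediate
5 | (1R,2R,6S)-2-[(2Z)-but-2-en-1-yl]-4,7,7-trimethylbicyclo[4.1.0]hept-3-en-2-ol | CC1=C[C@](O)(C/C=C\C)[C@@H]2[C@H](C1)C2(C)C | intermediate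
6 | 3-bromo-2-methoxyprop-1-ene | C=C(OC)CBr | starting material
7 | potassium alkoxide of 5 | CC1=C[C@]([O-])(C/C=C\C)[C@@H]2[C@H](C1)C2(C)C.[K+] | intermediate
8 | potassium (1R,4R,6S)-4-[(2S)-but-3-en-2-yl]-4,7,7-trimethylbicyclo[4.1.0]hept-2-en-2-olate | CC1(C)[C@H]2C[C@](C)([C@@H](C)C=C)C=C([O-])[C@@H]12.[K+] | intermediate
9 | (1R,3S,4R,6S)-4-[(2S)-but-3-en-2-yl]-3-(2-methoxyprop-2-en-1-yl)-4,7,7-trimethylbicyclo[4.1.0]heptan-2-one (10β-H epimer drawn) | CC1(C)[C@H]2C[C@](C)([C@@H](C)C=C)[C@H](CC(OC)=C)C(=O)[C@@H]12 | intermediate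
10 | (4S,5R,7S,8R,10S)-2-methoxy-8,11-cycloeremophil-2-en-9-one | CC1(C)[C@H]2C[C@@]3(C)[C@H](CC(OC)=C[C@@H]3C)C(=O)[C@@H]12 | intermediate
11 | potassium C9=C10 enolate of 10 | CC1(C)[C@H]2C[C@@]3(C)C(CC(OC)=C[C@@H]3C)=C([O-])[C@@H]12.[K+] | intermediate
12 | (4S,5R,7S,8R)-2-methoxy-9-(trimethylsilyloxy)-8,11-cycloeremophila-2,9-diene | CC1(C)[C@H]2C[C@@]3(C)C(CC(OC)=C[C@@H]3C)=C(O[Si](C)(C)C)[C@@H]12 | intermediate
13 | (4S,5R,7S,10S)-2-methoxy-9-(trimethylsilyloxy)eremophila-2,8,11-triene | C=C(C)[C@H]1C[C@@]2(C)[C@H](CC(OC)=C[C@@H]2C)C(O[Si](C)(C)C)=C1 | intermediate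
14 | lithium C8=C9 enolate from 13 | C=C(C)[C@H]1C[C@@]2(C)[C@H](CC(OC)=C[C@@H]2C)C([O-])=C1.[Li+] | intermediate
15 | (4S,5R,7R,8R,10S)-8-hydroxy-2-methoxyeremophila-2,11-dien-9-one | C=C(C)[C@H]1C[C@@]2(C)[C@H](CC(OC)=C[C@@H]2C)C(=O)[C@@H]1O | intermediate
16 | (R)-2-methylbutanoic acid | CC[C@@H](C)C(=O)O | starting material
17 | (4S,5R,7R,8R,10S)-2-methoxy-9-oxoeremophila-2,11-dien-8-yl (2R)-2-methylbutanoate | C=C(C)[C@H]1C[C@@]2(C)[C@H](CC(OC)=C[C@@H]2C)C(=O)[C@@H]1OC(=O)[C@H](C)CC | intermediate
18 | (4S,5R,7R,8R,9S,10S)-9-hydroxy-2-methoxyeremophila-2,11-dien-8-yl (2R)-2-methylbutanoate | C=C(C)[C@H]1C[C@@]2(C)[C@H](CC(OC)=C[C@@H]2C)[C@H](O)[C@@H]1OC(=O)[C@H](C)CC | intermediate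
19 | (E)-2-methylbut-2-enoyl chloride (tigloyl chloride) | C/C=C(\C)C(=O)Cl | starting material
20 | (4S,5R,7R,8R,9S,10S)-2-methoxy-8-[(2R)-2-methylbutanoyloxy]eremophila-2,11-dien-9-yl (2E)-2-methylbut-2-enoate | C=C(C)[C@H]1C[C@@]2(C)[C@H](CC(OC)=C[C@@H]2C)[C@H](OC(=O)/C(C)=C/C)[C@@H]1OC(=O)[C@H](C)CC | intermediate
21 | (4S,5R,7R,8R,9S,10S)-8-[(2R)-2-methylbutanoyloxy]-2-oxoeremophil-11-en-9-yl (2E)-2-methylbut-2-enoate, CNP0312791.1 | C=C(C)[C@H]1C[C@@]2(C)[C@H](CC(=O)C[C@@H]2C)[C@H](OC(=O)/C(C)=C/C)[C@@H]1OC(=O)[C@H](C)CC | target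

**Totals**
Total step count: 11. Longest linear sequence: 11 steps (1 → 21).

**Steps most likely to fail**

Step 3 (tandem oxy-Cope/alkylation). The tertiary homoallylic alkoxide may fragment by retro-allylation instead of rearranging, or the hindered enolate may O-alkylate. The fallback sets out from 2 and comes back at 9. It makes the C4–C5 bond by a Hosomi–Sakurai conjugate crotylation of 2 with (Z)-crotyltrimethylsilane and TiCl4 in CH2Cl2 at −78 °C, anti to the cyclopropane. This gives (1R,4S,6S)-4-[(2S)-but-3-en-2-yl]-4,7,7-trimethylbicyclo[4.1.0]heptan-2-one F1. The open transition state gives lower C4 control than the oxy-Cope, so the C4 epimers would need separating. C10 is the only enolisable position of this ketone, so KHMDS followed by bromide 6 gives 9.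

Step 6 (thermal homodienyl shift). The tetrasubstituted C10 terminus or the neighbouring 14-methyl may keep the endo methyl from reaching C10. The fallback sets out from 10 and comes back at 13 by an ionic instead of a pericyclic opening, with TMSOTf and 2,6-lutidine in CH2Cl2 at −78 → 0 °C. Silyl activation of the cyclopropyl ketone cleaves C8–C11 to the tertiary cation and the C8=C9 silyl enol ether, and the base removes a methyl proton. No new compound is made on the way (none F0). C10 is not reset in this variant, so only the 10β-H epimer of 10 gives 13 directly. Any 10α-H material would be equilibrated later at ketone 15 with DBU; the cis fusion is favoured there because a trans fusion would force the 7β-isopropenyl group syn-axial to the 14-methyl.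

Step 10 (tigloylation). The axial 9α-OH is hindered, and under basic acylation the O-8 ester can migrate so that the acyl groups end up exchanged. The fallback sets out from 15 and comes back at 20 with the order of acylation reversed. TESCl and imidazole give (4S,5R,7R,8R,10S)-2-methoxy-8-(triethylsilyloxy)eremophila-2,11-dien-9-one F2. L-Selectride gives (4S,5R,7R,8R,9S,10S)-2-methoxy-8-(triethylsilyloxy)eremophila-2,11-dien-9-ol F3. Tigloyl chloride 19 with DMAP and Et3N gives (4S,5R,7R,8R,9S,10S)-2-methoxy-8-(triethylsilyloxy)eremophila-2,11-dien-9-yl (2E)-2-methylbut-2-enoate F4. Buffered HF·pyridine gives (4S,5R,7R,8R,9S,10S)-8-hydroxy-2-methoxyeremophila-2,11-dien-9-yl (2E)-2-methylbut-2-enoate F5. Steglich esterification of the now free equatorial 8-OH with 16 (DCC, DMAP) gives 20.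

**Further compounds**
F1 | step 3 | (1R,4S,6S)-4-[(2S)-but-3-en-2-yl]-4,7,7-trimethylbicyclo[4.1.0]heptan-2-one | CC1(C)[C@H]2C[C@](C)([C@@H](C)C=C)CC(=O)[C@@H]12
F0 | step 6 | none | none
F2 | step 10 | (4S,5R,7R,8R,10S)-2-methoxy-8-(triethylsilyloxy)eremophila-2,11-dien-9-one | C=C(C)[C@H]1C[C@@]2(C)[C@H](CC(OC)=C[C@@H]2C)C(=O)[C@@H]1O[Si](CC)(CC)CC
F3 | step 10 | (4S,5R,7R,8R,9S,10S)-2-methoxy-8-(triethylsilyloxy)eremophila-2,11-dien-9-ol | C=C(C)[C@H]1C[C@@]2(C)[C@H](CC(OC)=C[C@@H]2C)[C@H](O)[C@@H]1O[Si](CC)(CC)CC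
F4 | step 10 | (4S,5R,7R,8R,9S,10S)-2-methoxy-8-(triethylsilyloxy)eremophila-2,11-dien-9-yl (2E)-2-methylbut-2-enoate | C=C(C)[C@H]1C[C@@]2(C)[C@H](CC(OC)=C[C@@H]2C)[C@H](OC(=O)/C(C)=C/C)[C@@H]1O[Si](CC)(CC)CC
F5 | step 10 | (4S,5R,7R,8R,9S,10S)-8-hydroxy-2-methoxyeremophila-2,11-dien-9-yl (2E)-2-methylbut-2-enoate | C=C(C)[C@H]1C[C@@]2(C)[C@H](CC(OC)=C[C@@H]2C)[C@H](OC(=O)/C(C)=C/C)[C@@H]1O
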